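The isoflavone is disconnected at C3–C4 and O1–C2 of ring C, back to a 2'-O-MOM chalcone epoxide that already carries every carbon and oxygen of the target. With BF3 and then methanolic HCl in one flask, the ring A aroyl carbon (future C4) shifts to the benzylic carbon (future C3), the MOM ether is lost, and the phenol closes ring C on the new formyl carbon (C2). The step exploits the 2,4,5-trimethoxyphenyl ring B on C3: its 2'- and 4'-methoxy groups stabilise a cation there, so no electrophilic oxidant threatens the C8 prenyl alkene. The precursor comes from Claisen–Schmidt condensation and nucleophilic epoxidation.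

Key step: step 6

Remark: compounds 7 and 9 to 12 are racemates or stereoisomer mixtures; this has no consequence, because every stereocentre becomes an sp2 carbon when ring C turns aromatic.

Step 1
Reactants: 1 2,4-dihydroxyacetophenone; 2 prenyl bromide (1-bromo-3-methylbut-2-ene)
Product: 3 2,4-dihydroxy-3-(3-methylbut-2-enyl)acetophenone
Conditions: KOH (10% aq), 2 (0.9 equiv) added slowly, 0 °C to rt; then dil. HCl; chromatography
Reagents that add atoms: none
Why: Phenoxide C-alkylation (nuclear prenylation): in water the dianion of 1 is solvated at oxygen and reacts as a carbon nucleophile at C3, the ring carbon flanked by both phenoxide oxygens, so 3 should be the main monoalkylation product, and chromatography should free it from the 5-prenyl, diprenyl and O-prenyl isomers and from recovered 1.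

Step 2
Reactants: 3 2,4-dihydroxy-3-(3-methylbut-2-enyl)acetophenone
Product: 4 2-hydroxy-4-methoxy-3-(3-methylbut-2-enyl)acetophenone
Conditions: MeI (1.05 equiv), K2CO3, acetone, rt to 40 °C
Reagents that add atoms: methyl iodide, CI
Why: Williamson ether synthesis in which the weak base ionises only the free 4-hydroxyl, while the 2-hydroxyl is held in a hydrogen bond to the acetyl oxygen and should stay unalkylated with one equivalent of MeI.

Step 3
Reactants: 4 2-hydroxy-4-methoxy-3-(3-methylbut-2-enyl)acetophenone
Product: 5 4-methoxy-2-(methoxymethoxy)-3-(3-methylbut-2-enyl)acetophenone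
Conditions: NaH (1.1 equiv), DMF, 0 °C; then MOMCl, 0 °C to rt
Reagents that add atoms: chloromethyl methyl ether, COCCl
Why: MOM protection by O-alkylation of the sodium phenoxide with a reactive alpha-chloro ether: irreversible deprotonation by NaH breaks the chelate, and the acetal masks the future O1 through the basic steps, where a free 2'-hydroxyl would close to a flavanone, aurone or flavonol.

Step 4
Reactants: 5 4-methoxy-2-(methoxymethoxy)-3-(3-methylbut-2-enyl)acetophenone; 6 2,4,5-trimethoxybenzaldehyde
Product: 8 (E)-1-[4-methoxy-2-(methoxymethoxy)-3-(3-methylbut-2-enyl)phenyl]-3-(2,4,5-trimethoxyphenyl)prop-2-en-1-one, via aldol adduct 7 (not isolated)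
Conditions: KOH, EtOH–H2O, rt
Reagents that add atoms: none
Why: Claisen–Schmidt condensation: the methyl ketone enolate adds to the non-enolisable aldehyde to give aldol 7, and E1cB loss of water under equilibrating conditions should give the conjugated E-enone, while the MOM ether and the prenyl group are inert to hydroxide.

Step 5
Reactants: 8 (E)-chalcone
Product: 9 racemic trans-[4-methoxy-2-(methoxymethoxy)-3-(3-methylbut-2-enyl)phenyl][3-(2,4,5-trimethoxyphenyl)oxiran-2-yl]methanone (2S,3R enantiomer drawn)
Conditions: H2O2 (30% aq), NaOH (2 M aq), MeOH–THF, 0 °C to rt; extraction, drying over K2CO3, crude used at once without silica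
Reagents that add atoms: hydrogen peroxide, OO
Why: Weitz–Scheffer epoxidation: the hydroperoxide anion adds to the enone beta carbon and the enolate then displaces hydroxide from the O–O bond, which sets the two new stereocentres trans to each other (racemic) through the less crowded enolate rotamer, while the electron-rich prenyl alkene is no acceptor for a nucleophilic oxidant and the MOM ether prevents Algar–Flynn–Oyamada cyclisation.

Step 6
Reactants: 9 racemic trans-chalcone epoxide
Product: 13 prebarbigerone [7-methoxy-8-(3-methylbut-2-enyl)-3-(2,4,5-trimethoxyphenyl)chromen-4-one], via MOM-protected alpha-formyl deoxybenzoin 10 (not isolated), via free-phenol alpha-formyl deoxybenzoin 11 (not isolated), via 2-hydroxyisoflavanone 12 (not isolated)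
Conditions: BF3·OEt2 (0.3 equiv), CH2Cl2, −40 to −20 °C; then HCl (1 M in MeOH) added to the same flask, −20 to 40 °C
Reagents that add atoms: none
Why: BF3 binds the oxirane oxygen and the C–O bond at the benzylic carbon ionises, since the 2'- and 4'-methoxy groups of ring B stabilise that cation, after which the ring A aroyl carbon shifts from the alpha carbon to the cationic carbon (forming C3–C4) and the alpha carbon collapses to the formyl carbon C2 of 10. The closest known reaction is the Meinwald rearrangement of alpha,beta-epoxy ketones with acyl migration, as applied to 2'-O-protected chalcone epoxides to reach alpha-formyl deoxybenzoins and isoflavones. Methanolic HCl then cleaves the MOM acetal to phenol 11, whose oxygen adds to the formyl carbon in a 6-exo-trig closure (O1–C2, ring C) to give hemiacetal 12, and loss of water to the aromatic 4-pyranone should drive the sequence to 13. No stereocentre has to be controlled: the two oxirane centres and the centres of 10, 11 and 12 all become sp2 carbons of ring C. The step needs opening at the benzylic and not the alpha carbon, migration of acyl and not hydride (which would give a 1,2-diketone), and no capture of the cation by the ring A oxygen (which would give a dihydroflavonol); the cation-stabilising ring B, the high migratory aptitude of an acyl group next to an oxirane, and the MOM ether that stays in place through the cold aprotic BF3 stage should secure these. The C8 prenyl alkene should survive because no electrophilic oxidant is used, the Lewis acid contact is short and cold, and the free phenol beside it is trapped by the formyl group before it can add to the alkene to form a chroman.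

Compound list
1 | 2,4-dihydroxyacetophenone | CC(=O)c1ccc(O)cc1O | starting material
2 | prenyl bromide (1-bromo-3-methylbut-2-ene) | CC(C)=CCBr | starting material
3 | 2,4-dihydroxy-3-(3-methylbut-2-enyl)acetophenone | CC(=O)c1ccc(O)c(CC=C(C)C)c1O | intermediate
4 | 2-hydroxy-4-methoxy-3-(3-methylbut-2-enyl)acetophenone | CC(=O)c1ccc(OC)c(CC=C(C)C)c1O | intermediate
5 | 4-methoxy-2-(methoxymethoxy)-3-(3-methylbut-2-enyl)acetophenone | CC(=O)c1ccc(OC)c(CC=C(C)C)c1OCOC | intermediate
6 | 2,4,5-trimethoxybenzaldehyde | COc1cc(OC)c(C=O)cc1OC | starting material
7 | 3-hydroxy-1-[4-methoxy-2-(methoxymethoxy)-3-(3-methylbut-2-enyl)phenyl]-3-(2,4,5-trimethoxyphenyl)propan-1-one, racemic aldol adduct, not isolated | COCOc1c(CC=C(C)C)c(OC)ccc1C(=O)CC(O)c1cc(OC)c(OC)cc1OC | intermediate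
8 | (E)-1-[4-methoxy-2-(methoxymethoxy)-3-(3-methylbut-2-enyl)phenyl]-3-(2,4,5-trimethoxyphenyl)prop-2-en-1-one | COCOc1c(CC=C(C)C)c(OC)ccc1C(=O)/C=C/c1cc(OC)c(OC)cc1OC | intermediate
9 | trans-[4-methoxy-2-(methoxymethoxy)-3-(3-methylbut-2-enyl)phenyl][3-(2,4,5-trimethoxyphenyl)oxiran-2-yl]methanone, racemic, (2S,3R) enantiomer drawn | COCOc1c(CC=C(C)C)c(OC)ccc1C(=O)[C@H]1O[C@@H]1c1cc(OC)c(OC)cc1OC | intermediate
10 | 3-[4-methoxy-2-(methoxymethoxy)-3-(3-methylbut-2-enyl)phenyl]-3-oxo-2-(2,4,5-trimethoxyphenyl)propanal, racemic and enolisable, not isolated | COCOc1c(CC=C(C)C)c(OC)ccc1C(=O)C(C=O)c1cc(OC)c(OC)cc1OC | intermediate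
11 | 3-[2-hydroxy-4-methoxy-3-(3-methylbut-2-enyl)phenyl]-3-oxo-2-(2,4,5-trimethoxyphenyl)propanal, racemic and enolisable, not isolated | COc1cc(OC)c(C(C=O)C(=O)c2ccc(OC)c(CC=C(C)C)c2O)cc1OC | intermediate
12 | 2-hydroxy-7-methoxy-8-(3-methylbut-2-enyl)-3-(2,4,5-trimethoxyphenyl)chroman-4-one, mixture of racemic diastereomers, not isolated | COc1cc(OC)c(C2C(O)Oc3c(CC=C(C)C)c(OC)ccc3C2=O)cc1OC | intermediate
13 | prebarbigerone, 7-methoxy-8-(3-methylbut-2-enyl)-3-(2,4,5-trimethoxyphenyl)chromen-4-one | COc1cc(OC)c(-c2coc3c(CC=C(C)C)c(OC)ccc3c2=O)cc1OC | target

Total step count: 6. Longest linear sequence: 6 steps (1 to 13); aldehyde 6 and bromide 2 are bought.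

Steps most likely to fail

Step 6. After the oxirane ionises, the ring A ether oxygen may capture the benzylic cation with loss of the methoxymethyl group before the aroyl group has migrated. A hydride may also shift in place of the acyl group, or the briefly free phenol may add to the prenyl alkene under acid. The fallback sets out from 5 and comes back to the route at 13. Pd-catalysed alpha-arylation of ketone 5 with commercial 1-bromo-2,4,5-trimethoxybenzene (Pd2(dba)3, XPhos, NaOtBu, toluene, 80 °C) should give 1-[4-methoxy-2-(methoxymethoxy)-3-(3-methylbut-2-enyl)phenyl]-2-(2,4,5-trimethoxyphenyl)ethanone F1. Condensation of this deoxybenzoin with N,N-dimethylformamide dimethyl acetal (toluene, 90 °C) should give the enaminone 3-(dimethylamino)-1-[4-methoxy-2-(methoxymethoxy)-3-(3-methylbut-2-enyl)phenyl]-2-(2,4,5-trimethoxyphenyl)prop-2-en-1-one F2, in which the future C2 is already bonded to C3. Dilute methanolic HCl should then remove the MOM group, and the phenol should displace dimethylamine by addition–elimination to close ring C and give 13. This is the classical deoxybenzoin route to isoflavones and needs neither epoxide nor rearrangement.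

Step 1. Alkylation may go to oxygen, to C5 or twice, so that little of the C3 isomer is recovered. The fallback sets out from 1 and comes back at 3. The non-chelated 4-hydroxyl of 1 is alkylated with 3-chloro-3-methylbut-1-yne (K2CO3, KI and CuI as catalysts, acetone, reflux) to give 4-(1,1-dimethylprop-2-ynyloxy)-2-hydroxyacetophenone F3. Semihydrogenation (H2, Pd/CaCO3 poisoned with Pb(OAc)2, quinoline, EtOAc) should give 4-(1,1-dimethylallyloxy)-2-hydroxyacetophenone F4. Heating F4 in N,N-diethylaniline at about 130 °C should bring about an aromatic Claisen rearrangement that delivers the allyl terminus as a normal prenyl group to C3 and so gives 3. C3 is the ortho carbon favoured by the bond fixation that the chelated 2-hydroxy ketone imposes on ring A.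

Step 5. Conjugate addition of hydroperoxide may be slow on an enone deactivated by the electron-rich ring B, and the very labile benzylic C–O bond of the product may open by solvolysis during reaction or work-up. The fallback sets out from 5 and comes back at 9. The lithium enolate of 5 (LiN(SiMe3)2, THF, −78 °C) is chlorinated with p-toluenesulfonyl chloride to give 2-chloro-1-[4-methoxy-2-(methoxymethoxy)-3-(3-methylbut-2-enyl)phenyl]ethanone F5. A Darzens condensation of F5 with aldehyde 6 (NaOMe, MeOH–THF, 0 °C) should then give the trans epoxy ketone 9 directly. It forms the alpha–beta bond and the oxirane together and needs neither chalcone 8 nor an oxidant.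

Further compounds
F1 | step 6 | 1-[4-methoxy-2-(methoxymethoxy)-3-(3-methylbut-2-enyl)phenyl]-2-(2,4,5-trimethoxyphenyl)ethanone | COCOc1c(CC=C(C)C)c(OC)ccc1C(=O)Cc1cc(OC)c(OC)cc1OC
F2 | step 6 | 3-(dimethylamino)-1-[4-methoxy-2-(methoxymethoxy)-3-(3-methylbut-2-enyl)phenyl]-2-(2,4,5-trimethoxyphenyl)prop-2-en-1-one, alkene geometry not defined | COCOc1c(CC=C(C)C)c(OC)ccc1C(=O)C(=CN(C)C)c1cc(OC)c(OC)cc1OC
F3 | step 1 | 4-(1,1-dimethylprop-2-ynyloxy)-2-hydroxyacetophenone | CC(=O)c1ccc(OC(C)(C)C#C)cc1O
F4 | step 1 | 4-(1,1-dimethylallyloxy)-2-hydroxyacetophenone | CC(=O)c1ccc(OC(C)(C)C=C)cc1O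
F5 | step 5 | 2-chloro-1-[4-methoxy-2-(methoxymethoxy)-3-(3-methylbut-2-enyl)phenyl]ethanone | ClCC(=O)c1ccc(OC)c(CC=C(C)C)c1OCOC
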